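The ent-labdane core is cut at C5–C10 and C8–C9. This uses the ring B sequence C8 (methylene carbon), C9 (H, C11 side chain) and quaternary C10 (CH3), which adjoins ring A (C1–C5, C10) with its symmetric C4 next to C5–H. One auxiliary-controlled intramolecular Diels–Alder reaction closes rings A and B and sets C5, C8, C9 and C10. Its precursor is the acyclic (R)-4-benzyloxazolidinone imide of a (2E,8E,10E)-3-methylundecatrienoic acid: E-β-methylenoyl dienophile (C9=C10), C1–C4 tether ending in a malonate carbon, and 1-silyloxydiene (C5–C8). Afterwards the imide carbonyl becomes C11, the C8 oxygen becomes the exocyclic methylene, and the diester becomes the two CH2OAc groups.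

Key step: step 7

Remark on the structure: the target SMILES decodes as (5S,9R,10S) in labdane numbering. H-5 is trans to CH3-10, C11 is cis to CH3-10 (ent-labdane series), the side chain is 12E, and C4 is not stereogenic. Labdane numbering is used for all compounds. Xc = (R)-4-benzyl-2-oxooxazolidin-3-yl, TBS = tert-butyldimethylsilyl.
Assumption: compounds 1, 4, 9, 12 and 21 are taken as catalogue chemicals.

Step 1
Reactants: 1 5-chloropent-1-yne
Product: 3 (E)-5-chloro-1-iodo-2-methylpent-1-ene, via alkenyldimethylalane 2 (not isolated)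
Conditions: Me3Al (2 equiv), Cp2ZrCl2 (20 mol %), CH2Cl2, 0 °C → rt; then I2, THF, −30 → 0 °C
Reagents that add atoms: trimethylaluminium, C[Al](C)C; iodine, II
Why: Zirconium-catalysed carboalumination (Negishi) adds CH3 and Al syn to the terminal alkyne with Al at the terminus and iodinolysis keeps the geometry, so the E trisubstituted alkene (future C20 methyl cis to C11) is fixed here and the primary chloride is spared.

Step 2
Reactants: 3 (E)-5-chloro-1-iodo-2-methylpent-1-ene; 4 dimethyl 2-allylmalonate
Product: 7 dimethyl 2-allyl-2-[(E)-5-iodo-4-methylpent-4-en-1-yl]malonate, via sodium enolate 5 (not isolated), via diiodide 6 (not isolated)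
Conditions: 4 (1.25 equiv), NaH (1.2 equiv), DMF, 0 °C → rt; then 3, NaI (20 mol %), 60 °C
Reagents that add atoms: none
Why: Malonic ester alkylation (SN2) helped by Finkelstein exchange of chloride for iodide builds the quaternary but non-stereogenic C4, and the soft enolate leaves the alkenyl iodide and its geometry untouched.

Step 3
Reactants: 7 dimethyl 2-allyl-2-[(E)-5-iodo-4-methylpent-4-en-1-yl]malonate
Product: 8 (2E)-7,7-bis(methoxycarbonyl)-3-methyldeca-2,9-dienoic acid
Conditions: CO (1 atm), Pd(OAc)2 (5 mol %), PPh3 (15 mol %), H2O (10 equiv), Et3N (3 equiv), DMF, 50 °C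
Reagents that add atoms: carbon monoxide, [C-]#[O+]; water, O
Why: Palladium-catalysed hydroxycarbonylation of an alkenyl iodide (oxidative addition to zerovalent palladium, CO insertion, hydrolysis of the acylpalladium) proceeds with retention of the E geometry, and CO capture is far faster than a medium-ring Heck closure onto the allyl group.

Step 4
Reactants: 8 (2E)-7,7-bis(methoxycarbonyl)-3-methyldeca-2,9-dienoic acid; 9 (R)-4-benzyloxazolidin-2-one
Product: 11 (R)-4-benzyl-3-[(2E)-7,7-bis(methoxycarbonyl)-3-methyldeca-2,9-dienoyl]oxazolidin-2-one, via mixed pivalic anhydride 10 (not isolated)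
Conditions: PivCl, Et3N (2.2 equiv), THF, −20 °C; then LiCl, 9, −20 °C → rt
Reagents that add atoms: none
Why: N-Acylation of the oxazolidinone through a mixed pivalic anhydride with LiCl activation needs no strong base, so the malonate esters and the E enoyl geometry are kept and the auxiliary stereocentre is simply imported.

Step 5
Reactants: 11 allyl imide; 12 (E)-crotonaldehyde
Product: 13 (R)-4-benzyl-3-[(2E,9E)-7,7-bis(methoxycarbonyl)-3-methyl-11-oxoundeca-2,9-dienoyl]oxazolidin-2-one
Conditions: 12 (5 equiv), second-generation Grubbs catalyst RuCl2(=CHPh)(PCy3)(SIMes) (3 mol %), CH2Cl2, 40 °C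
Reagents that add atoms: none
Why: Olefin cross-metathesis of an unhindered terminal alkene with an excess of an electron-poor partner gives the E enal under thermodynamic control, while the trisubstituted, acceptor-substituted C9=C10 bond does not engage the ruthenium carbene.

Step 6
Reactants: 13 enal imide
Product: 14 (R)-4-benzyl-3-[(2E,8E,10E)-11-(tert-butyldimethylsilyloxy)-7,7-bis(methoxycarbonyl)-3-methylundeca-2,8,10-trienoyl]oxazolidin-2-one
Conditions: TBSOTf (1.2 equiv), Et3N (2.5 equiv), CH2Cl2, −78 → 0 °C; filtration through Et3N-deactivated silica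
Reagents that add atoms: tert-butyldimethylsilyl triflate, CC(C)(C)[Si](C)(C)OS(=O)(=O)C(F)(F)F
Why: Soft enolisation (O-silylation of the aldehyde, then removal of a γ-proton at C5 by Et3N) gives the silyl dienol ether, E at C7=C8 from the s-trans enal and E at C5=C6 because allylic strain keeps quaternary C4 away from C7, and the less basic imide is not silylated by the small excess at low temperature.

Step 7
Reactants: 14 silyloxytrienoyl imide
Product: 15 trans-fused Δ6-octalin imide (5S,8R,9S,10R; auxiliary 4R) carrying C4(CO2Me)2 plus C8-OTBS plus C9-C(=O)Xc plus C10-CH3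
Conditions: Me2AlCl (3–4 equiv, 1 M in hexanes), CH2Cl2, −78 → −20 °C; then aq. NaHCO3
Reagents that add atoms: none
Why: Excess Me2AlCl (two equivalents build the cationic bidentate aluminium chelate of the imide, the rest only occupies the two ester carbonyls and scavenges protons) locks the enoyl unit s-cis and lowers its LUMO, so the tethered donor diene adds in a normal-electron-demand, concerted but strongly asynchronous [4+2] cycloaddition in which C5–C10 runs ahead of C8–C9. The closest known reaction type is the dialkylaluminium chloride-promoted intramolecular Diels–Alder reaction of (E,E,E)-trienoyl oxazolidinones to trans-fused bicycles, from which this case departs only in the β-methyl group and the donor diene. Ring B (C5–C10) is the new cyclohexene assembled from the four diene carbons C5–C8 and the two dienophile carbons C9 and C10, while ring A (C1–C5, C10) closes through the same C5–C10 bond in a 6-exo sense (C9 stays outside ring A) with the C1–C4 tether folded as a chair. C9 and C10 are set in the absolute sense by the auxiliary, whose benzyl group covers one face of the planar chelate so that the diene bonds to the C9 Re face, and their relative configuration (C11 cis to the C10 methyl) is carried over from the E dienophile. C5 follows from the carbonyl-endo, tether-anti transition state together with the E C5=C6 bond (H-5 trans to the methyl, hence a trans-decalin), and C8 follows from the E enol ether under the same endo rule (OTBS cis to C11). The step needs regio-, endo/exo and π-facial selectivity: the first is enforced by the tether and matched by polarity (donor-remote C5 to acceptor β-carbon C10), the second comes from the chelated carbonyl and the geminal diester that favours the folded chair, and the third from the benzyl group.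

Step 8
Reactants: 15 trans-fused Δ6-octalin imide
Product: 16 saturated trans-decalin imide (5S,8R,9S,10R; auxiliary 4R)
Conditions: H2 (1 atm), 10% Pd/C, EtOAc, rt
Reagents that add atoms: none
Why: Heterogeneous catalytic hydrogenation saturates the only remaining olefinic bond (cis-disubstituted C6=C7) without creating a stereocentre, and the C-benzyl group, silyl ether, esters and imide are inert in neutral EtOAc.

Step 9
Reactants: 16 saturated trans-decalin imide
Product: 18 C11 carboxylic acid (5S,8R,9S,10R), via peroxy acid 17 (not isolated)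
Conditions: LiOH·H2O (2 equiv), 30% H2O2 (8 equiv), THF/H2O 3:1, 0 °C → rt; aq. Na2SO3; 1 M HCl to pH 3
Reagents that add atoms: hydrogen peroxide (as LiOOH), OO
Why: Hydroperoxide cleavage of an N-acyloxazolidinone: the small α-effect nucleophile HOO− attacks the exocyclic carbonyl even of hindered imides, sulfite reduces the peracid, the quaternary-carbon methyl esters resist at 0 °C, and the equatorial C9 substituent has no drive to epimerise.

Step 10
Reactants: 18 C11 carboxylic acid
Product: 19 C11 primary alcohol (5S,8R,9R,10R)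
Conditions: BH3·THF (2.5 equiv), THF, 0 °C → rt; then aq. NH4Cl
Reagents that add atoms: none
Why: Chemoselective borane reduction of a carboxylic acid (via the acyloxyborane) is much faster than ester reduction, so only C11 is taken to the primary alcohol and no stereocentre is touched.

Step 11
Reactants: 19 C11 primary alcohol
Product: 20 C11 primary iodide (5S,8R,9S,10R)
Conditions: I2 (1.5 equiv), PPh3 (1.5 equiv), imidazole (3 equiv), CH2Cl2, 0 °C → rt
Reagents that add atoms: iodine, II
Why: Appel-type iodination (Garegg–Samuelsson conditions) displaces the alkoxyphosphonium ion at primary C11 by iodide under nearly neutral conditions that spare silyl ether and esters.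

Step 12
Reactants: 21 propargyl alcohol
Product: 23 (E)-3-iodo-2-methylprop-2-en-1-ol, via alkenylalane 22 (not isolated)
Conditions: Me3Al (3 equiv), Cp2ZrCl2 (25 mol %), CH2Cl2, 0 °C → rt; then I2, THF, −30 → 0 °C
Reagents that add atoms: trimethylaluminium, C[Al](C)C; iodine, II
Why: Zirconium-catalysed carboalumination (Negishi) of the aluminium alkoxide of propargyl alcohol is a syn addition with Al at the terminus, and iodinolysis with retention gives the E iodoalkene that carries C12, C13, C14 and C16.

Step 13
Reactants: 23 (E)-3-iodo-2-methylprop-2-en-1-ol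
Product: 24 (E)-tert-butyl[(3-iodo-2-methylallyl)oxy]dimethylsilane
Conditions: TBSCl, imidazole, CH2Cl2, 0 °C → rt
Reagents that add atoms: tert-butyldimethylsilyl chloride, CC(C)(C)[Si](C)(C)Cl
Why: Standard silylation of a primary allylic alcohol removes the acidic proton that would quench the organozinc reagent, and it uses the same silyl group as C8 so that both fall in one later step.

Step 14
Reactants: 20 C11 primary iodide; 24 (E)-tert-butyl[(3-iodo-2-methylallyl)oxy]dimethylsilane
Product: 26 bis-silyl ether with the C11–C12 bond in place (5S,8R,9S,10R,12E), via alkylzinc iodide 25 (not isolated)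
Conditions: Zn dust (3 equiv, activated with BrCH2CH2Br and Me3SiCl), LiCl (1.5 equiv), THF, 40 °C; then 24 (1.3 equiv), PdCl2(dppf) (5 mol %), THF, rt → 50 °C
Reagents that add atoms: none
Why: LiCl-assisted direct zinc insertion turns the primary iodide into an ester-tolerant alkylzinc iodide, and Negishi sp3–sp2 cross-coupling with the alkenyl iodide forms C11–C12 with retention of the E geometry, the wide-bite-angle dppf ligand favouring reductive elimination over β-hydride loss from C9.

Step 15
Reactants: 26 bis-silyl ether
Product: 27 C8,C14-diol (5S,8R,9S,10R,12E)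
Conditions: 48% aq. HF, MeCN, 0 °C → rt
Reagents that add atoms: none
Why: Acidic fluoride desilylation cleaves the primary allylic and the hindered axial C8 silyl ethers together, and the methyl esters and the trisubstituted alkene are stable to dilute HF.

Step 16
Reactants: 27 C8,C14-diol
Product: 28 C8-keto C14-enal (5S,9S,10R,12E)
Conditions: Dess–Martin periodinane (3 equiv), CH2Cl2, 0 °C → rt
Reagents that add atoms: none
Why: Dess–Martin oxidation converts the allylic alcohol into the E enal and the C8 carbinol into the ketone in one mild operation, erasing the C8 stereocentre as planned and leaving C9 in its favoured equatorial configuration.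

Step 17
Reactants: 28 C8-keto C14-enal
Product: 29 dimethyl ent-labda-8(17),12E,14-triene-18,19-dioate (5S,9R,10S)
Conditions: Ph3PCH3Br (6 equiv), KOt-Bu (5.5 equiv), THF, 0 °C; then 28, 0 → 45 °C
Reagents that add atoms: methyltriphenylphosphonium bromide (as its ylide), C[P+](c1ccccc1)(c1ccccc1)c1ccccc1.[Br-]
Why: Twofold Wittig methylenation installs C15 at the reactive enal first and C17 at the hindered C8 ketone on warming, the hindered esters survive the ylide, and any enolisation returns C9 to the equatorial (correct) configuration.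

Step 18
Reactants: 29 triene diester
Product: 30 ent-labda-8(17),12E,14-triene-18,19-diol (5S,9R,10S)
Conditions: LiAlH4 (4 equiv), THF, 0 °C → reflux; then H2O, aq. NaOH
Reagents that add atoms: none
Why: Hydride reduction with LiAlH4 takes both hindered methyl esters to the neopentyl primary alcohols, and C=C bonds that carry no acceptor group are inert to it.

Step 19
Reactants: 30 triene diol
Product: 31 ent-labda-8(17),12E,14-triene-18,19-diyl diacetate (5S,9R,10S), CNP0129553.1
Conditions: Ac2O (4 equiv), pyridine, DMAP (10 mol %), CH2Cl2, rt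
Reagents that add atoms: acetic anhydride, CC(=O)OC(C)=O
Why: DMAP-catalysed acetylation esterifies both primary neopentyl alcohols under mild basic conditions that do not isomerise the exocyclic alkene or the diene.

Compound list
1 | 5-chloropent-1-yne | C#CCCCCl | starting material
2 | (E)-(5-chloro-2-methylpent-1-en-1-yl)dimethylalane | C[Al](C)/C=C(C)/CCCCl | intermediate
3 | (E)-5-chloro-1-iodo-2-methylpent-1-ene | I/C=C(C)/CCCCl | intermediate
4 | dimethyl 2-allylmalonate | C=CCC(C(=O)OC)C(=O)OC | starting material
5 | sodium enolate of dimethyl 2-allylmalonate | [Na+].C=CC[C-](C(=O)OC)C(=O)OC | intermediate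
6 | (E)-1,5-diiodo-2-methylpent-1-ene | I/C=C(C)/CCCI | intermediate
7 | dimethyl 2-allyl-2-[(E)-5-iodo-4-methylpent-4-en-1-yl]malonate | I/C=C(C)/CCCC(CC=C)(C(=O)OC)C(=O)OC | intermediate
8 | (2E)-7,7-bis(methoxycarbonyl)-3-methyldeca-2,9-dienoic acid | OC(=O)/C=C(C)/CCCC(CC=C)(C(=O)OC)C(=O)OC | intermediate
9 | (R)-4-benzyloxazolidin-2-one | O=C1N[C@H](Cc2ccccc2)CO1 | starting material
10 | mixed anhydride of 8 and pivalic acid | CC(C)(C)C(=O)OC(=O)/C=C(C)/CCCC(CC=C)(C(=O)OC)C(=O)OC | intermediate
11 | (R)-4-benzyl-3-[(2E)-7,7-bis(methoxycarbonyl)-3-methyldeca-2,9-dienoyl]oxazolidin-2-one | O=C(/C=C(C)/CCCC(CC=C)(C(=O)OC)C(=O)OC)N1[C@H](Cc2ccccc2)COC1=O | intermediate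
12 | (E)-crotonaldehyde | C/C=C/C=O | starting material
13 | (R)-4-benzyl-3-[(2E,9E)-7,7-bis(methoxycarbonyl)-3-methyl-11-oxoundeca-2,9-dienoyl]oxazolidin-2-one | O=C(/C=C(C)/CCCC(C/C=C/C=O)(C(=O)OC)C(=O)OC)N1[C@H](Cc2ccccc2)COC1=O | intermediate
14 | (R)-4-benzyl-3-[(2E,8E,10E)-11-(tert-butyldimethylsilyloxy)-7,7-bis(methoxycarbonyl)-3-methylundeca-2,8,10-trienoyl]oxazolidin-2-one (key-step precursor) | O=C(/C=C(C)/CCCC(C(=O)OC)(C(=O)OC)/C=C/C=C/O[Si](C)(C)C(C)(C)C)N1[C@H](Cc2ccccc2)COC1=O | intermediate
15 | trans-fused Δ6-octalin imide (key-step product): C4(CO2Me)2, C6=C7, axial C8-OTBS, equatorial C9-C(=O)Xc, C10-CH3; (5S,8R,9S,10R), auxiliary 4R; H-5 trans to CH3-10, C11 and OTBS cis to CH3-10 | O=C(N1[C@H](Cc2ccccc2)COC1=O)[C@@H]3[C@H](O[Si](C)(C)C(C)(C)C)C=C[C@@H]4C(C(=O)OC)(C(=O)OC)CCC[C@@]34C | intermediate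
16 | 6,7-dihydro derivative of 15, (5S,8R,9S,10R), auxiliary 4R | O=C(N1[C@H](Cc2ccccc2)COC1=O)[C@@H]3[C@H](O[Si](C)(C)C(C)(C)C)CC[C@@H]4C(C(=O)OC)(C(=O)OC)CCC[C@@]34C | intermediate
17 | C11 peroxy acid, (5S,8R,9S,10R) | OOC(=O)[C@@H]1[C@H](O[Si](C)(C)C(C)(C)C)CC[C@@H]2C(C(=O)OC)(C(=O)OC)CCC[C@@]12C | intermediate
18 | C11 carboxylic acid with C8-OTBS and C4(CO2Me)2, (5S,8R,9S,10R) | OC(=O)[C@@H]1[C@H](O[Si](C)(C)C(C)(C)C)CC[C@@H]2C(C(=O)OC)(C(=O)OC)CCC[C@@]12C | intermediate
19 | C11 primary alcohol, (5S,8R,9R,10R) | OC[C@@H]1[C@H](O[Si](C)(C)C(C)(C)C)CC[C@@H]2C(C(=O)OC)(C(=O)OC)CCC[C@@]12C | intermediate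
20 | C11 primary iodide, (5S,8R,9S,10R) | IC[C@@H]1[C@H](O[Si](C)(C)C(C)(C)C)CC[C@@H]2C(C(=O)OC)(C(=O)OC)CCC[C@@]12C | intermediate
21 | propargyl alcohol | C#CCO | starting material
22 | (E)-alkenyldimethylalane of propargyl alcohol, O-bound to AlMe2 | C[Al](C)/C=C(C)/CO[Al](C)C | intermediate
23 | (E)-3-iodo-2-methylprop-2-en-1-ol | OC/C(C)=C/I | intermediate
24 | (E)-tert-butyl[(3-iodo-2-methylallyl)oxy]dimethylsilane | CC(C)(C)[Si](C)(C)OC/C(C)=C/I | intermediate
25 | C11 alkylzinc iodide, (5S,8R,9S,10R) | I[Zn]C[C@@H]1[C@H](O[Si](C)(C)C(C)(C)C)CC[C@@H]2C(C(=O)OC)(C(=O)OC)CCC[C@@]12C | intermediate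
26 | C8,C14-bis(TBS ether) with 12E alkene and C4(CO2Me)2, (5S,8R,9S,10R) | CC(C)(C)[Si](C)(C)OC/C(C)=C/C[C@@H]1[C@H](O[Si](C)(C)C(C)(C)C)CC[C@@H]2C(C(=O)OC)(C(=O)OC)CCC[C@@]12C | intermediate
27 | C8,C14-diol, (5S,8R,9S,10R,12E) | OC/C(C)=C/C[C@@H]1[C@H](O)CC[C@@H]2C(C(=O)OC)(C(=O)OC)CCC[C@@]12C | intermediate
28 | C8-keto C14-enal, (5S,9S,10R,12E) | O=C/C(C)=C/C[C@@H]1C(=O)CC[C@@H]2C(C(=O)OC)(C(=O)OC)CCC[C@@]12C | intermediate
29 | dimethyl ent-labda-8(17),12E,14-triene-18,19-dioate, (5S,9R,10S) | C=C/C(C)=C/C[C@@H]1C(=C)CC[C@@H]2C(C(=O)OC)(C(=O)OC)CCC[C@@]12C | intermediate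
30 | ent-labda-8(17),12E,14-triene-18,19-diol, (5S,9R,10S) | C=C/C(C)=C/C[C@@H]1C(=C)CC[C@@H]2C(CO)(CO)CCC[C@@]12C | intermediate
31 | ent-labda-8(17),12E,14-triene-18,19-diyl diacetate, (5S,9R,10S), CNP0129553.1 | C=C/C(C)=C/C[C@@H]1C(=C)CC[C@@H]2C(COC(C)=O)(COC(C)=O)CCC[C@@]12C | target

Total step count: 19. Longest linear sequence: 17 (steps 1–11 and 14–19). Steps 12 and 13 form the two-step side branch.

Steps most likely to fail

Step 7.
- What may go wrong: the crowded C5–C10 bond (next to quaternary C4, creating quaternary C10) may form too slowly. Lewis-acid-induced desilylation of the dienol ether, ionisation of the allylic silyl ether in the product, or a stop after the first bond could then compete. Endo and facial selectivity may also erode under the influence of the β-methyl group.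
- Fallback, from acid 8 back to acid 18: Lewis acid activation and auxiliary control are given up in favour of a thermal cycloaddition of a simple ester followed by resolution.
- Acid 8 is alkylated with BnBr and K2CO3 in DMF to the benzyl ester F1.
- Cross-metathesis with 12 under the conditions of step 5 gives the benzyl ester enal F2.
- TBSOTf and Et3N give the benzyl ester silyl dienol ether F3.
- Heating in toluene (BHT, base-washed sealed tube, 180–200 °C) should give the racemic trans-fused cycloadduct F4, to be separated from any cis-fused isomer.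
- H2 over Pd/C saturates C6=C7 and cleaves the benzyl ester in the same operation to the racemic acid F5.
- Preparative chromatography on a chiral stationary phase delivers 18.

Step 14.
- What may go wrong: zinc insertion at the hindered primary iodide may be slow, the organozinc may be protonated, or β-hydride elimination from the alkylpalladium may outrun coupling.
- Fallback, from alcohol 19 back to keto-enal 28: the side chain is built by olefination instead of cross-coupling, which also makes steps 11–13 unnecessary.
- Dess–Martin oxidation of 19 gives the C11 aldehyde F6.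
- Wittig reaction with Ph3P=CHOMe gives the enol ether F7.
- Dilute HCl in THF gives the homologous C12 aldehyde F8.
- The stabilised ylide Ph3P=C(CH3)CHO in toluene at 90 °C gives the (E)-enal silyl ether F9.
- Aqueous HF in MeCN frees the C8 hydroxy enal F10.
- Dess–Martin oxidation gives 28.

Step 9.
- What may go wrong: C11 sits between quaternary C10 and the axial C8 silyloxy group, so attack at the exocyclic carbonyl may be slow. Opening of the oxazolidinone ring or base-induced loss of silanol could then compete.
- Fallback, from imide 16 back to alcohol 19: acyl transfer to sulfur replaces hydrolysis, and steps 9 and 10 are bypassed.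
- LiSEt (EtSH, n-BuLi, THF, 0 °C) converts 16 into the S-ethyl thioester F11.
- NaBH4 in EtOH reduces the thioester selectively in the presence of the methyl esters to 19.

Further compounds
F1 | step 7 | benzyl (2E)-7,7-bis(methoxycarbonyl)-3-methyldeca-2,9-dienoate | O=C(/C=C(C)/CCCC(CC=C)(C(=O)OC)C(=O)OC)OCc1ccccc1
F2 | step 7 | benzyl (2E,9E)-7,7-bis(methoxycarbonyl)-3-methyl-11-oxoundeca-2,9-dienoate | O=C(/C=C(C)/CCCC(C/C=C/C=O)(C(=O)OC)C(=O)OC)OCc1ccccc1
F3 | step 7 | benzyl (2E,8E,10E)-11-(tert-butyldimethylsilyloxy)-7,7-bis(methoxycarbonyl)-3-methylundeca-2,8,10-trienoate | O=C(/C=C(C)/CCCC(C(=O)OC)(C(=O)OC)/C=C/C=C/O[Si](C)(C)C(C)(C)C)OCc1ccccc1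
F4 | step 7 | racemic trans-fused Δ6-octalin C11 benzyl ester, relative configuration as in 15 (one enantiomer drawn) | O=C(OCc1ccccc1)[C@@H]2[C@H](O[Si](C)(C)C(C)(C)C)C=C[C@@H]3C(C(=O)OC)(C(=O)OC)CCC[C@@]23C
F5 | step 7 | racemate of acid 18 (one enantiomer drawn) | OC(=O)[C@@H]1[C@H](O[Si](C)(C)C(C)(C)C)CC[C@@H]2C(C(=O)OC)(C(=O)OC)CCC[C@@]12C
F6 | step 14 | C11 aldehyde with C8-OTBS and C4(CO2Me)2 | O=C[C@@H]1[C@H](O[Si](C)(C)C(C)(C)C)CC[C@@H]2C(C(=O)OC)(C(=O)OC)CCC[C@@]12C
F7 | step 14 | C11=C12 methyl enol ether (E/Z mixture) | COC=C[C@@H]1[C@H](O[Si](C)(C)C(C)(C)C)CC[C@@H]2C(C(=O)OC)(C(=O)OC)CCC[C@@]12C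
F8 | step 14 | homologous C12 aldehyde | O=CC[C@@H]1[C@H](O[Si](C)(C)C(C)(C)C)CC[C@@H]2C(C(=O)OC)(C(=O)OC)CCC[C@@]12C
F9 | step 14 | (12E)-C14 enal with C8-OTBS | O=C/C(C)=C/C[C@@H]1[C@H](O[Si](C)(C)C(C)(C)C)CC[C@@H]2C(C(=O)OC)(C(=O)OC)CCC[C@@]12C
F10 | step 14 | (12E)-C14 enal with free C8-OH | O=C/C(C)=C/C[C@@H]1[C@H](O)CC[C@@H]2C(C(=O)OC)(C(=O)OC)CCC[C@@]12C
F11 | step 9 | C11 S-ethyl thioester with C8-OTBS and C4(CO2Me)2 | CCSC(=O)[C@@H]1[C@H](O[Si](C)(C)C(C)(C)C)CC[C@@H]2C(C(=O)OC)(C(=O)OC)CCC[C@@]12C
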